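## Structural features

The target is a resveratrol trimer. Its core is an indane (C1–C3, C3a–C7a) whose benzo ring carries hydroxyl groups at C5 and C7. C2 of the indane is bonded to C4' of a trans-2,3-diaryl-2,3-dihydrobenzofuran (O1', C2'–C7a'; 4-hydroxyphenyl on C2', 3,5-dihydroxyphenyl on C3', hydroxyl on C6'), and C3 carries a secondary carbinol carbon Ca. C1 and Ca each bear a 4-hydroxyphenyl group.

Four contiguous stereocentres, C1 (S), C2 (R), C3 (S) and Ca (S), form one chain with the ring substituents all trans. The pair C2' (R)/C3' (R) lies just across the C2–C4' bond, with no rigid relay between the two sets.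

The compound has eight free phenols and is sensitive to oxidation. The Ca–OH is a 4-hydroxybenzylic alcohol and the C2'–O1' bond a 4-hydroxybenzylic ether; both ionise to quinone methide-type species under acid or hot base. Late Lewis-acid demethylation and hydrogenolysis are therefore unsafe.

The real difficulties are the crowded C2–C3 bond between two tertiary benzylic carbons, the all-trans C1/C2/C3 array, and the relation of that array to C2'/C3'.

The key step exploits two facts. C2–C3 joins the alkene carbons of two 4-hydroxystilbene units (C1=C2 of the benzofuran stilbene, Ca=C3 of the resveratrol unit). C1 and Ca both carry 4-hydroxyphenyl groups. As a cyclobutane C1–C2–C3–Ca, the two units hold C2 and C3 in the target configuration, and the C1–Ca bond can later be opened oxidatively to two quinone methides, one of which is captured by C7a of the resorcinol ring on C3.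

## Logic of the disconnections

**28 to 27.** The four aryl O–acetyl bonds of the benzofuran half are cut last. They stay until the end because they keep the three rings of that half out of the oxidation and ring-closure chemistry. The gain is a final step that touches no carbon framework. The forward step must be nucleophilic and nearly neutral, so that neither Ca–OH nor C2'–O1' ionises.

**27 to 24 (through 26 and 25).** C1–C7a and Ca–OH are cut and C1 is rejoined to Ca, turning the indane and its side chain into the cyclobutane C1–C2–C3–Ca. The cut is made here because both C1 and Ca carry 4-hydroxyphenyl groups, so a two-electron oxidation can open exactly this strained bond. The gain is that C1 and Ca need no control at the earlier stage; only C2 and C3 must be right. The forward step must break only C1–Ca, close C7a onto C1 before tautomerisation or hydration at C1, and hydrate Ca from the correct face. The ring closure to be suppressed is that of C5' onto Ca, not a closure at C1.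

**24 to 23.** Four Si–O bonds are cut (two silyl ethers, both ends of the strap). The strap is needed only for the photoreaction. The gain is that one operation frees exactly the four phenols the oxidation needs. The forward desilylation must not generate phenoxides, or acetyl groups would migrate.

**23 to 22.** C2–C3 and C1–Ca are cut (retro [2+2]). This is the only cut that forms the hindered C2–C3 bond and sets C2 and C3 together. The gain is two E-stilbenes joined only by a removable strap. The forward step must be head-to-head, syn, and selective for one face of the C1=C2 alkene.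

**22 to 19, 20 and 14 (through 21).** The two Si–O(aryl) bonds of the strap are cut. The strap is the only link between the halves, so each half can be made alone. The forward step must silylate two different phenols one after the other without moving acetyl groups.

**14 to 11 and 12 (through 13).** The bond between C4' and the alkene carbon (the future C2) and one O–Si bond are cut. The stilbene phenol is thereby distinguished from the four others automatically, because it arrives on its own piece with its own protecting group. The gain is an aryl bromide and a commercial styrene. The forward coupling must work at an ortho-substituted bromide, give the E alkene and spare the acetates.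

**11 to 9 (through 10).** Four O–acetyl and four O–methyl bonds are exchanged and C2' is inverted. Methyl ethers are needed for the carbene chemistry and acetates for the end game. The exchange is placed at the bromide stage, before any acid-sensitive stilbene exists. The forward demethylation must also equilibrate C2' to trans without destroying the benzylic ether.

**9 to 6 (through 8 and 7).** The C2'–C3' bond is cut (retro C–H insertion). This places C3' under catalyst control and reduces the heterocycle to an achiral diaryl ketone. The forward sequence needs a hydrazone at a ketone with two ortho substituents and a highly enantioselective insertion.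

**6 to 4 and 5; 4 to 1 and 2 (through 3).** The benzylic O–CH2 bond and the aryl–carbonyl bond are cut. The bromine that becomes C4' must be present from the start, because C4' is meta to both ring oxygens and cannot be functionalised later. The gain is three commercial arenes. The forward acylation must go next to bromine, and only the methyl ortho to the carbonyl may be lost.

**19 to 16 and 17 (through 18); 16 to 15.** The alkene–aryl bond, one O–acetyl and two O–Si bonds are cut. The 3,5-disilyl-4'-hydroxy pattern cannot be made by selective silylation of the free triphenol, whose 4'-hydroxyl is the most reactive, so the stilbene is assembled from two differently protected pieces. The forward deacetylation must leave the aryl silyl ethers intact.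

## Other disconnections considered

**Alternative 1:** The cut removes three bonds of the benzofuran benzene ring (C3a'–C7a', C4'–C5', C6'–C7'), so the central arene and the dihydrofuran are made last from three alkynes.

- **Forward key step:** Cp*RuCl(cod) couples diyne A2 with ethynylboronate A3 to give A1. In A2, an alkyne on indane C2 is tethered through C3'–C2'–O1' to a terminal ynol ether. C–B oxidation and deprotection follow.
- **In favour:** C2 carries only a slim alkyne until the end, so the crowded C2–C4' junction is never made by coupling at a hindered arene. Ruthenacycle formation from 1,6-diynes normally places the substituent of the third alkyne meta to the bulkier terminus, which is C6'. All stereocentres are set earlier by independent steps, so the relation between the indane and C2'/C3' does not rest on remote induction. On this point the alternative is better than the chosen plan.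
- **Against:** The key step creates no stereocentre and no bond of the indane. The complete indane with C1, C2, C3 and Ca has to be made separately. C2'/C3' must be carried in an open chain, with a propargylic and benzylic C3'–H next to an acid- and base-sensitive ynol ether. Seven benzyl ethers must be removed beside two benzylic C–O bonds.
- **Comparison:**
  - Structure: the chosen plan follows the two stilbene halves and forms C2–C3; alternative 1 is convergent only at C4'.
  - Mechanism: a thermal, metal-templated cyclotrimerisation is more secure than a diradical photoreaction followed by an untested fragmentation. The alternative is the better here.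
  - Step economy: the chosen plan is clearly shorter, because one photoreaction and one oxidation replace a full indane synthesis.

**Alternative 2:** The cut is C3–C3a (retro ring contraction), so the indane comes from the six-membered 1,2-dihydronaphthalene A5, in which Ca is still a ring carbon.

- **Forward key step:** PhI(OH)OTs in methanol places trivalent iodine on C3 and methoxy on Ca. C3a then migrates from Ca to C3 with loss of iodobenzene, and Ca leaves the ring as the aryl ketone of A4. Reduction and demethylation follow.
- **In favour:** Ring contraction of 1,2-dihydronaphthalenes to trans-substituted indanes is a known reaction type. The migration is stereospecific, so C3 is set trans to the C2 substituent by a well-defined ionic event. Ca arrives as a ketone, so its configuration can be set, and corrected, by a separate hydride reduction. On control of Ca the alternative is better than hydration of a quinone methide.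
- **Against:** The alkene of A5 is trisubstituted and carries an electron-rich aryl group, so addition without migration, dehydrogenation to the naphthalene and oxidation of the methoxyarenes all compete. The methyl ethers force a Lewis-acid demethylation that the Ca carbinol would not survive, so demethylation must precede reduction. A5, with C1/C2 trans and the benzofuran attached, is itself a long synthesis with the same problem of relating C1/C2 to C2'/C3'.
- **Comparison:**
  - Structure: the alternative only reorganises a ring and forms neither C2–C3 nor C1–C2.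
  - Mechanism: it is as well defined as, or better defined than, diradical closure.
  - Step economy: the chosen plan is shorter.

**Alternative 3:** The cuts are C2–C4' and C3–Ca around a cyclopentanone; the resorcinol ring (C3a–C7a) is built later on the ketone carbon and its methylene.

- **Forward key step:** Zincate A9, made from bromide A8, adds to C2 of enone A7 anti to the C1 aryl group. The enolate is trapped at C3 by aldehyde A10 to give A6.
- **In favour:** One stereocentre (C1 of A7) relays to C2 and C3 through trans addition and trans trapping, so the all-trans array comes from reliable substrate control. Enantiopure A7 and A8 fix the relation between the ring and C2'/C3' without remote induction. On both points the alternative is better than the chosen plan. Three fragments are joined in one flask.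
- **Against:** The aryl group to be transferred is ortho-substituted by the bulky C3' centre and must compete with methyl transfer. The aldol centre Ca is only moderately controlled. A6 is a β-hydroxy ketone prone to retro-aldol cleavage and epimerisation at C3, yet it must survive a multistep benzannulation that turns C=O and CH2 into C3a and C7a of a 1,3-dioxygenated benzene. The benzyl ethers again require hydrogenolysis beside benzylic C–O bonds.
- **Comparison:**
  - Structure: the chosen plan takes the resorcinol ring from a commercial arene instead of building it.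
  - Mechanism: the polar three-component coupling is more predictable.
  - Step economy: the alternative is far worse because of the benzannulation.

Key step: step 13

**Remarks before the steps**

- Atom labels (indane C1–C3, C3a–C7a; carbinol carbon Ca; primed dihydrobenzofuran atoms) are kept for the corresponding atoms of all intermediates.
- Rh2(PTAD)4 is defined as the enantiomer that gives the (3'R) series in step 4. One calibration run settles the choice.
- Structures 22 and 23 were checked atom by atom against 28: C2'/C3' are (R,R), and the cyclobutane carries C2 (R) and C3 (S) as in 28.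
- The bulky silyl ethers on the resorcinol ring of 22 are kept deliberately: they are what should make stacking on the C3'-aryl face of the benzofuran costly.

## Steps

Step 1
Reactants: 1 1-bromo-3,5-dimethoxybenzene; 2 3,5-dimethoxybenzoyl chloride
Product: 4 (2-bromo-6-hydroxy-4-methoxyphenyl)(3,5-dimethoxyphenyl)methanone, via dimethoxy ketone 3 (not isolated)
Conditions: AlCl3 (3 equiv), CH2Cl2, 0 °C → rt
Reagents that add atoms: none
Why: Friedel–Crafts acylation at the carbon of 1 that is para to one methoxy group, ortho to the other and next to bromine, the usual site for this arene; excess AlCl3 then removes only the methyl group ortho to the carbonyl through its six-membered chelate, as in the classical synthesis of 2-hydroxy-4-methoxybenzophenones.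

Step 2
Reactants: 4 (2-bromo-6-hydroxy-4-methoxyphenyl)(3,5-dimethoxyphenyl)methanone; 5 4-methoxybenzyl chloride
Product: 6 {2-bromo-4-methoxy-6-[(4-methoxyphenyl)methoxy]phenyl}(3,5-dimethoxyphenyl)methanone
Conditions: K2CO3, Bu4NI (cat.), DMF, 60 °C
Reagents that add atoms: none
Why: Williamson etherification of the chelated phenol; the benzylic CH2 becomes C2' and its ring the C2' aryl group.

Step 3
Reactants: 6 {2-bromo-4-methoxy-6-[(4-methoxyphenyl)methoxy]phenyl}(3,5-dimethoxyphenyl)methanone
Product: 7 hydrazone of 6 (E/Z mixture at C=N)
Conditions: N2H4·H2O (20 equiv), AcOH (0.2 equiv), EtOH, 100 °C, sealed tube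
Reagents that add atoms: hydrazine, NN
Why: Acid-catalysed condensation of a diaryl ketone with hydrazine; the carbonyl is flanked by bromine and the ether, hence the large excess and heat, and the electron-rich ring should not undergo displacement of bromide.

Step 4
Reactants: 7 hydrazone of 6
Product: 9 (2S,3R)-4-bromo-3-(3,5-dimethoxyphenyl)-6-methoxy-2-(4-methoxyphenyl)-2,3-dihydro-1-benzofuran (2,3-cis), via diazo compound 8 (not isolated)
Conditions: MnO2 (8 equiv), CH2Cl2, 0 °C, filtered through Celite; then Rh2(PTAD)4 (1 mol%, the enantiomer that delivers 9), CH2Cl2, 0 °C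
Reagents that add atoms: none
Why: Dehydrogenation of the hydrazone gives the diaryldiazomethane, and its carbene on divalent rhodium inserts into the ether C–H five atoms away (intramolecular C–H insertion of a donor/donor carbene), forming C2'–C3' and the dihydrofuran ring. The chiral carboxylate ligands set C3' (R) and the 2,3-cis relation typical of this insertion; C2' (S) is corrected in step 5.

Step 5
Reactants: 9 (2S,3R)-4-bromo-3-(3,5-dimethoxyphenyl)-6-methoxy-2-(4-methoxyphenyl)-2,3-dihydro-1-benzofuran
Product: 10 5-[(2R,3R)-4-bromo-6-hydroxy-2-(4-hydroxyphenyl)-2,3-dihydro-1-benzofuran-3-yl]benzene-1,3-diol (2,3-trans)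
Conditions: BBr3 (10 equiv), CH2Cl2, −78 → 0 °C; then H2O
Reagents that add atoms: none
Why: Lewis-acid cleavage of the four aryl methyl ethers; the same reagent reversibly ionises the C2'–O1' bond to the 4-oxybenzyl cation, and re-closure should give the more stable 2,3-trans ring, so C2' becomes R while C3' is untouched.

Step 6
Reactants: 10 5-[(2R,3R)-4-bromo-6-hydroxy-2-(4-hydroxyphenyl)-2,3-dihydro-1-benzofuran-3-yl]benzene-1,3-diol
Product: 11 5-[(2R,3R)-6-acetoxy-2-(4-acetoxyphenyl)-4-bromo-2,3-dihydro-1-benzofuran-3-yl]benzene-1,3-diyl diacetate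
Conditions: Ac2O, pyridine, DMAP (cat.), CH2Cl2, rt
Reagents that add atoms: acetic anhydride, CC(=O)OC(C)=O
Why: O-acetylation of all four phenols; the acetates deactivate the three rings of this half towards later oxidation and Friedel–Crafts attack and can be removed under mild nucleophilic conditions at the end.

Step 7
Reactants: 11 5-[(2R,3R)-6-acetoxy-2-(4-acetoxyphenyl)-4-bromo-2,3-dihydro-1-benzofuran-3-yl]benzene-1,3-diyl diacetate; 12 tert-butyl(4-ethenylphenoxy)dimethylsilane
Product: 13 5-[(2R,3R)-6-acetoxy-2-(4-acetoxyphenyl)-4-[(E)-2-(4-{[tert-butyl(dimethyl)silyl]oxy}phenyl)ethenyl]-2,3-dihydro-1-benzofuran-3-yl]benzene-1,3-diyl diacetate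
Conditions: Pd2(dba)3 (2.5 mol%), [HP(t-Bu)3]BF4 (10 mol%), Cy2NMe (1.5 equiv), 1,4-dioxane, 80 °C
Reagents that add atoms: none
Why: Mizoroki–Heck reaction: oxidative addition of zerovalent palladium to the ortho-substituted C4'–Br bond, insertion at the terminal alkene carbon and syn β-hydride elimination should give the E-stilbene; the hindered amine base leaves the aryl acetates and the silyl ether intact.

Step 8
Reactants: 13 the silyl ether from step 7
Product: 14 5-[(2R,3R)-6-acetoxy-2-(4-acetoxyphenyl)-4-[(E)-2-(4-hydroxyphenyl)ethenyl]-2,3-dihydro-1-benzofuran-3-yl]benzene-1,3-diyl diacetate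
Conditions: Et3N·3HF (5 equiv), THF/MeCN, rt
Reagents that add atoms: none
Why: Fluoride cleavage of the aryl silyl ether under slightly acidic conditions; no phenoxide is formed, so the four acetates should neither cleave nor migrate.

Step 9
Reactants: 15 5-bromobenzene-1,3-diol
Product: 16 1-bromo-3,5-bis[(tert-butyldimethylsilyl)oxy]benzene
Conditions: TBSCl (2.4 equiv), imidazole (5 equiv), DMF, rt
Reagents that add atoms: tert-butyldimethylsilyl chloride, CC(C)(C)[Si](C)(C)Cl
Why: Standard silylation of both phenols.

Step 10
Reactants: 16 1-bromo-3,5-bis[(tert-butyldimethylsilyl)oxy]benzene; 17 4-ethenylphenyl acetate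
Product: 18 4-[(E)-2-{3,5-bis[(tert-butyldimethylsilyl)oxy]phenyl}ethenyl]phenyl acetate
Conditions: Pd2(dba)3 (2.5 mol%), [HP(t-Bu)3]BF4 (10 mol%), Cy2NMe (1.5 equiv), 1,4-dioxane, 70 °C
Reagents that add atoms: none
Why: Mizoroki–Heck reaction giving the E-stilbene; building the stilbene from two differently protected halves gives the 3,5-disilyl, 4'-acyl pattern directly.

Step 11
Reactants: 18 4-[(E)-2-{3,5-bis[(tert-butyldimethylsilyl)oxy]phenyl}ethenyl]phenyl acetate
Product: 19 4-[(E)-2-{3,5-bis[(tert-butyldimethylsilyl)oxy]phenyl}ethenyl]phenol
Conditions: pyrrolidine (3 equiv), CH2Cl2, 0 °C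
Reagents that add atoms: none
Why: Aminolysis of the aryl acetate, an active ester, is fast at 0 °C, whereas aryl silyl ethers should not be attacked by a secondary amine in an aprotic solvent in that time.

Step 12
Reactants: 19 4-[(E)-2-{3,5-bis[(tert-butyldimethylsilyl)oxy]phenyl}ethenyl]phenol; 20 1,3-dichloro-1,1,3,3-tetraisopropyldisiloxane; 14 the tetraacetylated stilbene phenol from step 8
Product: 22 1-{4-[(E)-2-{3,5-bis[(tert-butyldimethylsilyl)oxy]phenyl}ethenyl]phenoxy}-3-{4-[(E)-2-{(2R,3R)-6-acetoxy-2-(4-acetoxyphenyl)-3-(3,5-diacetoxyphenyl)-2,3-dihydro-1-benzofuran-4-yl}ethenyl]phenoxy}-1,1,3,3-tetraisopropyldisiloxane, via chlorodisiloxane 21 (not isolated)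
Conditions: 20 (3 equiv), pyridine, CH2Cl2, 0 °C → rt; excess 20 and volatiles removed at 0.05 mbar; then 14 (0.9 equiv), pyridine, DMF, rt
Reagents that add atoms: none
Why: Stepwise silylation of two phenols by the two Si–Cl bonds; the excess of 20 in the first stage suppresses symmetric double substitution. Pyridine is used instead of imidazole or DMAP because it should not transfer acetyl groups from the aryl acetates of 14 to its free phenol.

Step 13
Reactants: 22 the disiloxane-strapped bis-stilbene from step 12
Product: 23 strapped syn head-to-head cyclobutane C1–C2–C3–Ca: C1 (S) and Ca (R) carry the two 4-oxyphenyl groups, cis and bridged by O–Si(iPr)2–O–Si(iPr)2–O; C3 (S) carries 3,5-bis[(tert-butyldimethylsilyl)oxy]phenyl and C2 (R) the (2R,3R)-tetraacetoxy dihydrobenzofuran-4-yl group, these two cis to each other and trans to the strapped pair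
Conditions: thioxanthone (20 mol%), degassed CH2Cl2 (0.002 M), 405 nm LED, −40 °C
Reagents that add atoms: none
Why: Thioxanthone, the only absorber at 405 nm, passes its triplet energy (about 65 kcal/mol) to one stilbene (about 49 kcal/mol); the twisted stilbene triplet bonds to the partner alkene held against it and the benzylic triplet 1,4-diradical closes after intersystem crossing, the closest known reaction type being the triplet-sensitised [2+2] photocycloaddition of tethered styrenes and stilbenes. The cyclobutane closes by recombination of the 1,4-diradical; the 15-membered strap ring (C1, two para-phenylene paths, O–Si–O–Si–O, Ca) is closed by the C1–Ca bond, the C2–C3 bond alone giving a 17-membered ring. C1 and Ca: the strap ties their 4-oxyphenyl groups together, so they end cis and head-to-head, since it cannot span a head-to-tail or an anti dimer. C3: fixed relative to C2 by the same face-to-face stacking, which puts the silylated resorcinol ring and the benzofuran ring cis; each is trans to the 4-oxyphenyl group across its former E alkene because the diradical closes from its less crowded rotamer. C2: its sense relative to C2'/C3' depends on which face of the C1=C2 alkene is stacked; in the preferred rotamer about C4'–C2 (C1 turned away from C3') the diacetoxyphenyl group on C3' covers one face of the benzofuran ring and the bulky bis(silyloxy)phenyl ring should stack on the other, which leads to C2 (R) and C3 (S). Ring closure has to outrun E/Z isomerisation, which the strap, high dilution and low temperature favour; Z isomers are re-sensitised, while the tetraarylcyclobutane has no low triplet and should not reopen. The two syn head-to-head diastereomers differ in their relation to the fixed C2'/C3' centres and are separable, so imperfect facial control would cost material but not enantiomeric purity.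

Step 14
Reactants: 23 the strapped cyclobutane from step 13
Product: 24 cyclobutane tetraol: C1 (S) and Ca (R) each bear 4-hydroxyphenyl (cis), C3 (S) bears 3,5-dihydroxyphenyl, C2 (R) bears the (2R,3R)-6-acetoxy-2-(4-acetoxyphenyl)-3-(3,5-diacetoxyphenyl)-2,3-dihydro-1-benzofuran-4-yl group
Conditions: Et3N·3HF (20 equiv), THF/MeCN, 40 °C
Reagents that add atoms: none
Why: Fluoride cleaves the two aryl silyl ethers and both Si–O(aryl) bonds of the strap, freeing the 4-hydroxyphenyl groups on C1 and Ca and the resorcinol ring on C3; the acidic fluoride source should leave the acetates in place, and the cyclobutane is inert.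

Step 15
Reactants: 24 the cyclobutane tetraol from step 14
Product: 27 (1S,2R,3S)-2-[(2R,3R)-6-acetoxy-2-(4-acetoxyphenyl)-3-(3,5-diacetoxyphenyl)-2,3-dihydro-1-benzofuran-4-yl]-3-[(S)-hydroxy(4-hydroxyphenyl)methyl]-1-(4-hydroxyphenyl)indane-5,7-diol, via bisquinone methide 25 (not isolated), via quinone methide indane 26 (not isolated)
Conditions: Ag2O (2.5 equiv), dry acetone (0.005 M), 0 °C, dark; then H2O (10 vol%), 0 °C → rt
Reagents that add atoms: water, O
Why: Proposed new method: monovalent silver oxidises one 4-hydroxyphenyl group to its phenoxyl radical, whose spin at the ring carbon attached to C1 (or Ca) makes the strained C1–Ca bond a β-bond; β-scission with release of the cyclobutane strain gives a quinone methide and a 4-hydroxybenzyl radical that is oxidised at once to the second quinone methide, the closest known reaction types being the ring opening of cyclobutylcarbinyl radicals and the one-electron 8–8' coupling of 4-hydroxystilbenes, which reaches the same kind of bis(quinone methide) from the other side. C2 and C3 are not touched; C7a of the free resorcinol ring should then add to C1 (five-membered ring, aryl on C1 trans to the C2 substituent, C1 S), whereas closure of the acetylated benzofuran ring (C5') onto Ca would be slow and trans-fused, and water should add to Ca on the face away from C2 in the conformer with C3–H in the plane of the quinone methide, which gives Ca (S).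

Step 16
Reactants: 27 the indane tetraacetate from step 15
Product: 28 (1S,2R,3S)-2-[(2R,3R)-3-(3,5-dihydroxyphenyl)-6-hydroxy-2-(4-hydroxyphenyl)-2,3-dihydro-1-benzofuran-4-yl]-3-[(S)-hydroxy(4-hydroxyphenyl)methyl]-1-(4-hydroxyphenyl)indane-5,7-diol (CNP0175860.1)
Conditions: N2H4·H2O (8 equiv), degassed THF, 0 °C → rt, argon
Reagents that add atoms: none
Why: Hydrazinolysis of aryl acetates is fast and nearly neutral, so the Ca carbinol should not ionise to a quinone methide and no stereocentre is touched; hydrazine also keeps the polyphenol in a reducing medium.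

## Compound list

1 | 1-bromo-3,5-dimethoxybenzene | COc1cc(Br)cc(OC)c1 | starting material
2 | 3,5-dimethoxybenzoyl chloride | COc1cc(OC)cc(C(Cl)=O)c1 | starting material
3 | (2-bromo-4,6-dimethoxyphenyl)(3,5-dimethoxyphenyl)methanone | COc1cc(OC)c(C(=O)c2cc(OC)cc(OC)c2)c(Br)c1 | intermediate (not isolated)
4 | (2-bromo-6-hydroxy-4-methoxyphenyl)(3,5-dimethoxyphenyl)methanone | COc1cc(O)c(C(=O)c2cc(OC)cc(OC)c2)c(Br)c1 | intermediate
5 | 4-methoxybenzyl chloride | COc1ccc(CCl)cc1 | starting material
6 | {2-bromo-4-methoxy-6-[(4-methoxyphenyl)methoxy]phenyl}(3,5-dimethoxyphenyl)methanone | COc1ccc(COc2cc(OC)cc(Br)c2C(=O)c2cc(OC)cc(OC)c2)cc1 | intermediate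
7 | hydrazone of 6 | COc1ccc(COc2cc(OC)cc(Br)c2C(=NN)c2cc(OC)cc(OC)c2)cc1 | intermediate
8 | diazo compound from 7 | COc1ccc(COc2cc(OC)cc(Br)c2C(=[N+]=[N-])c2cc(OC)cc(OC)c2)cc1 | intermediate (not isolated)
9 | (2S,3R)-4-bromo-3-(3,5-dimethoxyphenyl)-6-methoxy-2-(4-methoxyphenyl)-2,3-dihydro-1-benzofuran | Brc1cc(OC)cc2c1[C@@H](c1cc(OC)cc(OC)c1)[C@@H](c1ccc(OC)cc1)O2 | intermediate
10 | 5-[(2R,3R)-4-bromo-6-hydroxy-2-(4-hydroxyphenyl)-2,3-dihydro-1-benzofuran-3-yl]benzene-1,3-diol | Brc1cc(O)cc2c1[C@@H](c1cc(O)cc(O)c1)[C@H](c1ccc(O)cc1)O2 | intermediate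
11 | 5-[(2R,3R)-6-acetoxy-2-(4-acetoxyphenyl)-4-bromo-2,3-dihydro-1-benzofuran-3-yl]benzene-1,3-diyl diacetate | Brc1cc(OC(C)=O)cc2c1[C@@H](c1cc(OC(C)=O)cc(OC(C)=O)c1)[C@H](c1ccc(OC(C)=O)cc1)O2 | intermediate
12 | tert-butyl(4-ethenylphenoxy)dimethylsilane | C=Cc1ccc(O[Si](C)(C)C(C)(C)C)cc1 | starting material
13 | silyl-protected (2R,3R) tetraacetyl benzofuran E-stilbene | CC(C)(C)[Si](C)(C)Oc1ccc(/C=C/c2cc(OC(C)=O)cc3c2[C@@H](c2cc(OC(C)=O)cc(OC(C)=O)c2)[C@H](c2ccc(OC(C)=O)cc2)O3)cc1 | intermediate
14 | (2R,3R) tetraacetyl benzofuran E-stilbene with free 4-hydroxyl on the styryl ring | Oc1ccc(/C=C/c2cc(OC(C)=O)cc3c2[C@@H](c2cc(OC(C)=O)cc(OC(C)=O)c2)[C@H](c2ccc(OC(C)=O)cc2)O3)cc1 | intermediate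
15 | 5-bromobenzene-1,3-diol | Oc1cc(O)cc(Br)c1 | starting material
16 | 1-bromo-3,5-bis[(tert-butyldimethylsilyl)oxy]benzene | CC(C)(C)[Si](C)(C)Oc1cc(Br)cc(O[Si](C)(C)C(C)(C)C)c1 | intermediate
17 | 4-ethenylphenyl acetate | CC(=O)Oc1ccc(C=C)cc1 | starting material
18 | 4-[(E)-2-{3,5-bis[(tert-butyldimethylsilyl)oxy]phenyl}ethenyl]phenyl acetate | CC(=O)Oc1ccc(/C=C/c2cc(O[Si](C)(C)C(C)(C)C)cc(O[Si](C)(C)C(C)(C)C)c2)cc1 | intermediate
19 | 4-[(E)-2-{3,5-bis[(tert-butyldimethylsilyl)oxy]phenyl}ethenyl]phenol | Oc1ccc(/C=C/c2cc(O[Si](C)(C)C(C)(C)C)cc(O[Si](C)(C)C(C)(C)C)c2)cc1 | intermediate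
20 | 1,3-dichloro-1,1,3,3-tetraisopropyldisiloxane | CC(C)[Si](Cl)(C(C)C)O[Si](Cl)(C(C)C)C(C)C | starting material
21 | 1-chloro-3-aryloxy-1,1,3,3-tetraisopropyldisiloxane (aryl = the 4-styrylphenyl group of 19) | CC(C)[Si](Cl)(C(C)C)O[Si](C(C)C)(C(C)C)Oc1ccc(/C=C/c2cc(O[Si](C)(C)C(C)(C)C)cc(O[Si](C)(C)C(C)(C)C)c2)cc1 | intermediate (not isolated)
22 | disiloxane-strapped bis-stilbene | CC(C)[Si](C(C)C)(Oc1ccc(/C=C/c2cc(O[Si](C)(C)C(C)(C)C)cc(O[Si](C)(C)C(C)(C)C)c2)cc1)O[Si](C(C)C)(C(C)C)Oc1ccc(/C=C/c2cc(OC(C)=O)cc3c2[C@@H](c2cc(OC(C)=O)cc(OC(C)=O)c2)[C@H](c2ccc(OC(C)=O)cc2)O3)cc1 | intermediate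
23 | strapped syn head-to-head tetraarylcyclobutane, C1 (S), Ca (R), C3 (S), C2 (R) | CC(C)[Si]4(C(C)C)O[Si](C(C)C)(C(C)C)Oc1ccc(cc1)[C@H]2[C@@H](c1ccc(O4)cc1)[C@H](c1cc(O[Si](C)(C)C(C)(C)C)cc(O[Si](C)(C)C(C)(C)C)c1)[C@@H]2c2cc(OC(C)=O)cc3c2[C@@H](c2cc(OC(C)=O)cc(OC(C)=O)c2)[C@H](c2ccc(OC(C)=O)cc2)O3 | intermediate
24 | desilylated cyclobutane tetraol, C1 (S), Ca (R), C3 (S), C2 (R) | Oc1ccc(cc1)[C@H]2[C@@H](c1ccc(O)cc1)[C@H](c1cc(O)cc(O)c1)[C@@H]2c2cc(OC(C)=O)cc3c2[C@@H](c2cc(OC(C)=O)cc(OC(C)=O)c2)[C@H](c2ccc(OC(C)=O)cc2)O3 | intermediate
25 | bis(quinone methide), C2 (R), C3 (S) | O=C1C=CC(=C[C@H]([C@H](C=C2C=CC(=O)C=C2)c2cc(O)cc(O)c2)c2cc(OC(C)=O)cc3c2[C@@H](c2cc(OC(C)=O)cc(OC(C)=O)c2)[C@H](c2ccc(OC(C)=O)cc2)O3)C=C1 | intermediate (not isolated)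
26 | (1S,2S,3S)-indane with the quinone methide at Ca | Oc1ccc([C@H]2c3c(O)cc(O)cc3[C@@H](C=C3C=CC(=O)C=C3)[C@@H]2c2cc(OC(C)=O)cc3c2[C@@H](c2cc(OC(C)=O)cc(OC(C)=O)c2)[C@H](c2ccc(OC(C)=O)cc2)O3)cc1 | intermediate (not isolated)
27 | indane tetraacetate, (1S,2R,3S), Ca (S), (2'R,3'R) | Oc1ccc([C@H]2c3c(O)cc(O)cc3[C@@H]([C@H](O)c3ccc(O)cc3)[C@@H]2c2cc(OC(C)=O)cc3c2[C@@H](c2cc(OC(C)=O)cc(OC(C)=O)c2)[C@H](c2ccc(OC(C)=O)cc2)O3)cc1 | intermediate
28 | CNP0175860.1, (1S,2R,3S), Ca (S), (2'R,3'R) | Oc1ccc([C@H]2c3c(O)cc(O)cc3[C@@H]([C@H](O)c3ccc(O)cc3)[C@@H]2c2cc(O)cc3c2[C@@H](c2cc(O)cc(O)c2)[C@H](c2ccc(O)cc2)O3)cc1 | target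

## Step count and risk

Total steps: 16. Longest linear sequence: 13 steps (steps 1–8 and 12–16, from 1). The side branch is steps 9–11.

**Step 15 (Proposed new method).**
- What may go wrong: fragmentation going too far. After the C1–Ca bond has opened, the radical at Ca can also expel the C2–C3 bond (full cycloreversion to two stilbenes) before it is oxidised. Further risks are tautomerisation of the C1 quinone methide to a styrene (loss of the C2 centre), hydration at C1 ahead of ring closure, and low facial selectivity in the hydration at Ca.
- Fallback (known chemistry, oxidative phenol coupling): it sets out from 14. 14 and an excess of commercial resveratrol are oxidised together with FeCl3·6H2O in aqueous acetone. Recombination of the two stilbene phenoxyl radicals at their alkene carbons (the 8–8' mode of the biomimetic dimerisation of resveratrol) forms C2–C3 directly and gives 25 among its diastereomers and the homo-dimers. 25 closes and hydrates in the same flask as in step 15, and 27 is isolated by preparative HPLC, where the route is rejoined. The coupling is unselective, but every event is of a known type and no new isolated compound arises.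
- If only the hydration face is at fault, the Ca centre is equilibrated through 26 with a trace of acid in aqueous acetone and 27 is separated.

**Step 13 (key step).**
- What may go wrong: E/Z isomerisation outrunning ring closure because the 15-membered strap leaves the two alkenes too much freedom, and low facial selectivity with respect to C2'/C3'.
- Fallback: a shorter, stiffer one-silicon strap. It sets out from 19. tBu2Si(OTf)2 and 2,6-lutidine in CH2Cl2 at −78 °C give the aryloxysilyl triflate F1 (not isolated). 14 is added at rt to give the di-tert-butylsilylene-bridged bis-stilbene F2. Sensitised irradiation as in step 13 should give the cyclobutane F3 with a 13-membered strap, and Et3N·3HF removes all silicon to give 24, where the route is rejoined.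
- Separation of the two syn head-to-head diastereomers remains the answer to imperfect facial control.

**Step 4.**
- What may go wrong: diversion of the carbene (azine formation, oxidation back to 6) or erosion of enantio- and cis-selectivity, because the carbene carbon is flanked by bromine and the ether. The same crowding can make the hydrazone formation of step 3 sluggish.
- Fallback: an ortho-quinone methide/sulfur ylide [4+1] annulation with resolution, which needs neither hydrazone nor carbene. It sets out from 4. NaBH4 gives the diol F4. Sodium 4-methylbenzenesulfinate in aqueous formic acid gives the sulfone F5. F5 and the sulfonium salt F6 (from 5 and dimethyl sulfide) with Cs2CO3 in CH2Cl2 generate the ortho-quinone methide F7 (not isolated), which the benzylic ylide converts into the trans-2,3-diaryl-2,3-dihydrobenzofuran as a racemate. Chromatography on a chiral stationary phase gives the (2R,3R) tetramethyl ether F8, and BBr3 as in step 5 gives 10, where the route is rejoined.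

**Step 5.**
- What may go wrong: intermolecular Friedel–Crafts alkylation by the ring-opened C2' cation (oligomerisation), or incomplete equilibration at C2' under the Lewis acid.
- Fallback: nucleophilic demethylation without a Lewis acid. It sets out from 9. NaSEt in DMF at 120 °C cleaves the four methyl ethers by attack at methyl and gives the cis tetraphenol F9 as its phenoxide. Under the same basic conditions the 4-oxidophenyl group at C2' opens the ring reversibly to a quinone methide, the known alkaline cleavage mode of 4-hydroxybenzyl aryl ethers, and re-closure gives the trans isomer. Acidification gives 10, where the route is rejoined.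

**Step 12.**
- What may go wrong: acetyl transfer between the phenol and the aryl acetates of 14 under the basic silylation conditions, hydrolysis of the Si–Cl bond of 21, and formation of symmetric straps.
- Fallback: the strap is built first and the stilbenes last. It sets out from 20. 4-Vinylphenol (2 equiv, commercial solution) and pyridine give the bis(4-vinylphenoxy)disiloxane F10. A Mizoroki–Heck reaction of excess F10 with 16 gives the mono-stilbene F11, and a second Mizoroki–Heck reaction with 11 gives 22, where the route is rejoined.

## Further compounds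

F0 | step 15 | none | none
F1 | step 13 | di-tert-butyl(aryloxy)silyl triflate from 19 (not isolated) | CC(C)(C)[Si](OS(=O)(=O)C(F)(F)F)(Oc1ccc(/C=C/c2cc(O[Si](C)(C)C(C)(C)C)cc(O[Si](C)(C)C(C)(C)C)c2)cc1)C(C)(C)C
F2 | step 13 | di-tert-butylsilylene-bridged bis-stilbene | CC(C)(C)[Si](Oc1ccc(/C=C/c2cc(O[Si](C)(C)C(C)(C)C)cc(O[Si](C)(C)C(C)(C)C)c2)cc1)(Oc1ccc(/C=C/c2cc(OC(C)=O)cc3c2[C@@H](c2cc(OC(C)=O)cc(OC(C)=O)c2)[C@H](c2ccc(OC(C)=O)cc2)O3)cc1)C(C)(C)C
F3 | step 13 | silylene-bridged syn head-to-head cyclobutane, C1 (S), Ca (R), C3 (S), C2 (R) | CC(C)(C)[Si]4(C(C)(C)C)Oc1ccc(cc1)[C@H]2[C@@H](c1ccc(O4)cc1)[C@H](c1cc(O[Si](C)(C)C(C)(C)C)cc(O[Si](C)(C)C(C)(C)C)c1)[C@@H]2c2cc(OC(C)=O)cc3c2[C@@H](c2cc(OC(C)=O)cc(OC(C)=O)c2)[C@H](c2ccc(OC(C)=O)cc2)O3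
F4 | step 4 | 3-bromo-2-[(3,5-dimethoxyphenyl)(hydroxy)methyl]-5-methoxyphenol (racemic) | COc1cc(O)c(C(O)c2cc(OC)cc(OC)c2)c(Br)c1
F5 | step 4 | 3-bromo-2-[(3,5-dimethoxyphenyl)(4-methylbenzenesulfonyl)methyl]-5-methoxyphenol (racemic) | COc1cc(O)c(C(c2cc(OC)cc(OC)c2)S(=O)(=O)c2ccc(C)cc2)c(Br)c1
F6 | step 4 | (4-methoxybenzyl)dimethylsulfonium chloride | COc1ccc(C[S+](C)C)cc1.[Cl-]
F7 | step 4 | ortho-quinone methide from F5 (not isolated, alkene geometry open) | COC1=CC(=O)C(=Cc2cc(OC)cc(OC)c2)C(Br)=C1
F8 | step 4 | (2R,3R)-4-bromo-3-(3,5-dimethoxyphenyl)-6-methoxy-2-(4-methoxyphenyl)-2,3-dihydro-1-benzofuran | Brc1cc(OC)cc2c1[C@@H](c1cc(OC)cc(OC)c1)[C@H](c1ccc(OC)cc1)O2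
F9 | step 5 | 5-[(2S,3R)-4-bromo-6-hydroxy-2-(4-hydroxyphenyl)-2,3-dihydro-1-benzofuran-3-yl]benzene-1,3-diol | Brc1cc(O)cc2c1[C@@H](c1cc(O)cc(O)c1)[C@@H](c1ccc(O)cc1)O2
F10 | step 12 | 1,3-bis(4-ethenylphenoxy)-1,1,3,3-tetraisopropyldisiloxane | C=Cc1ccc(O[Si](C(C)C)(C(C)C)O[Si](C(C)C)(C(C)C)Oc2ccc(C=C)cc2)cc1
F11 | step 12 | 1-{4-[(E)-2-{3,5-bis[(tert-butyldimethylsilyl)oxy]phenyl}ethenyl]phenoxy}-3-(4-ethenylphenoxy)-1,1,3,3-tetraisopropyldisiloxane | CC(C)[Si](C(C)C)(Oc1ccc(/C=C/c2cc(O[Si](C)(C)C(C)(C)C)cc(O[Si](C)(C)C(C)(C)C)c2)cc1)O[Si](C(C)C)(C(C)C)Oc1ccc(C=C)cc1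
A1 | alternative 1 | benzyl- and silyl-protected skeleton of the target with a pinacolboronate at C6' | c1ccccc1COc1ccc([C@H]2c3c(OCc4ccccc4)cc(OCc4ccccc4)cc3[C@@H]([C@H](O[Si](C)(C)C(C)(C)C)c3ccc(OCc4ccccc4)cc3)[C@@H]2c2cc(B4OC(C)(C)C(C)(C)O4)cc3c2[C@@H](c2cc(OCc4ccccc4)cc(OCc4ccccc4)c2)[C@H](c2ccc(OCc4ccccc4)cc2)O3)cc1
A2 | alternative 1 | diyne: protected indane carrying at C2 the chain C≡C–C3'H(aryl)–C2'H(aryl)–O–C≡CH | c1ccccc1COc1ccc([C@H]2c3c(OCc4ccccc4)cc(OCc4ccccc4)cc3[C@@H]([C@H](O[Si](C)(C)C(C)(C)C)c3ccc(OCc4ccccc4)cc3)[C@@H]2C#C[C@@H](c2cc(OCc3ccccc3)cc(OCc3ccccc3)c2)[C@H](c2ccc(OCc3ccccc3)cc2)OC#C)cc1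
A3 | alternative 1 | 2-ethynyl-4,4,5,5-tetramethyl-1,3,2-dioxaborolane | C#CB1OC(C)(C)C(C)(C)O1
A4 | alternative 2 | all-trans 3-(4-methoxybenzoyl)indane, permethyl ether | COc1ccc([C@H]2c3c(OC)cc(OC)cc3[C@@H](C(=O)c3ccc(OC)cc3)[C@@H]2c2cc(OC)cc3c2[C@@H](c2cc(OC)cc(OC)c2)[C@H](c2ccc(OC)cc2)O3)cc1
A5 | alternative 2 | 1,2-trans-6,8-dimethoxy-1,4-bis(4-methoxyphenyl)-2-(tetramethoxy dihydrobenzofuran-4-yl)-1,2-dihydronaphthalene | COc1ccc([C@H]2c3c(OC)cc(OC)cc3C(c3ccc(OC)cc3)=C[C@@H]2c2cc(OC)cc3c2[C@@H](c2cc(OC)cc(OC)c2)[C@H](c2ccc(OC)cc2)O3)cc1
A6 | alternative 3 | all-trans 2,3,4-trisubstituted cyclopentanone anti aldol | c1ccccc1COc1ccc([C@H]2CC(=O)[C@@H]([C@H](O)c3ccc(OCc4ccccc4)cc3)[C@@H]2c2cc(OCc4ccccc4)cc3c2[C@@H](c2cc(OCc4ccccc4)cc(OCc4ccccc4)c2)[C@H](c2ccc(OCc4ccccc4)cc2)O3)cc1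
A7 | alternative 3 | (S)-4-[4-(benzyloxy)phenyl]cyclopent-2-en-1-one | c1ccccc1COc1ccc([C@H]2CC(=O)C=C2)cc1
A8 | alternative 3 | (2R,3R)-6-(benzyloxy)-2-[4-(benzyloxy)phenyl]-3-[3,5-bis(benzyloxy)phenyl]-4-bromo-2,3-dihydro-1-benzofuran | Brc1cc(OCc2ccccc2)cc2c1[C@@H](c1cc(OCc3ccccc3)cc(OCc3ccccc3)c1)[C@H](c1ccc(OCc3ccccc3)cc1)O2
A9 | alternative 3 | lithium aryl(dimethyl)zincate LiZnMe2Ar from A8 | [Li+].C[Zn-](C)c1cc(OCc2ccccc2)cc2c1[C@@H](c1cc(OCc3ccccc3)cc(OCc3ccccc3)c1)[C@H](c1ccc(OCc3ccccc3)cc1)O2
A10 | alternative 3 | 4-(benzyloxy)benzaldehyde | O=Cc1ccc(OCc2ccccc2)cc1
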